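**Retrosynthetic overview**

1. The target is cut at the C4(ring A)–vinyl bond (Heck) into 3,4-diacetoxystyrene and the peracetylated C4 bromide of the tris(dihydrobenzofuran). All methyl ethers are cleaved with BBr3 before the stilbene exists.
2. Feature: in ring C (the benzofuran bearing the 3,5-dihydroxyphenyl group) C2 is a 4-oxybenzylic carbon bound to O1, and C3 carries one H between two arenes (C3a and the resorcinol ring). O1–C2 and C3–H are therefore the two bonds of a Markovnikov addition of the ortho phenol O–H across a 1,1,2-triarylethene; rings B and A repeat the motif, with C3 bound to C4 of the neighbouring benzofuran.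
3. Each triarylethene comes from a 2-hydroxybenzophenone by 4-methoxybenzyl Grignard addition and dehydration. Each ketone comes from an aryl metal (3,5-dimethoxyphenyl Grignard, then the C4 aryllithium of ring C, then that of ring B) and 2-bromo-6-hydroxy-4-methoxybenzaldehyde (used as its isolated sodium phenolate with the aryllithiums), followed by MnO2.
4. Ring order: C (step 5), B (step 10), A (step 14). The C4 bromide left by each closure is the handle for the next ring and finally for the styryl group.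

Key step: step 5

**Remarks and abbreviations**

Assumption: 1, 3, 6 and 25 are bought (3 and 6 as THF solutions). The sense of induction of acid A must be found in a trial run; one enantiomer is used for the (2R,3R) rings and the other for the (2S,3S) ring.

- Acid A: imidodiphosphorimidate HN[P(=NSO2CF3)(O,O'-binaphthyldiyl)]2 built from two 3,3'-bis[3,5-bis(trifluoromethyl)phenyl]-1,1'-bi-2-naphthol units of like configuration, used as one enantiomer or its mirror image.
- ArC = (2R,3R)-3-(3,5-dimethoxyphenyl)-6-methoxy-2-(4-methoxyphenyl)-2,3-dihydro-1-benzofuran-4-yl.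
- ArBC = (2S,3S)-3-(ArC)-6-methoxy-2-(4-methoxyphenyl)-2,3-dihydro-1-benzofuran-4-yl.

**Route**

Step 1
Reactants: 1 2-bromo-4,6-dimethoxybenzaldehyde
Product: 2 2-bromo-6-hydroxy-4-methoxybenzaldehyde
Conditions: BCl3 (1.2 equiv), CH2Cl2, −78 → 0 °C; then H2O
Reagents that add atoms: none
Why: Chelation-directed BCl3 demethylation should remove only the methyl ether ortho to the formyl group, because boron binds the carbonyl oxygen and the neighbouring methoxy oxygen in a six-membered chelate.

Step 2
Reactants: 2 2-bromo-6-hydroxy-4-methoxybenzaldehyde; 3 (3,5-dimethoxyphenyl)magnesium chloride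
Product: 4 3-bromo-2-[(3,5-dimethoxyphenyl)(hydroxy)methyl]-5-methoxyphenol (racemic)
Conditions: 3 (2.5 equiv), THF, 0 → 23 °C; aq. NH4Cl
Reagents that add atoms: none
Why: Grignard 1,2-addition to a salicylaldehyde, in which the first equivalent only deprotonates the phenol; the carbinol centre is left racemic because step 3 removes it.

Step 3
Reactants: 4 3-bromo-2-[(3,5-dimethoxyphenyl)(hydroxy)methyl]-5-methoxyphenol
Product: 5 (2-bromo-6-hydroxy-4-methoxyphenyl)(3,5-dimethoxyphenyl)methanone
Conditions: activated MnO2 (15 equiv), CH2Cl2, 23 °C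
Reagents that add atoms: none
Why: MnO2 oxidation of a doubly benzylic alcohol should give the hydrogen-bonded 2-hydroxybenzophenone without touching the phenol or the aryl bromide.

Step 4
Reactants: 5 (2-bromo-6-hydroxy-4-methoxyphenyl)(3,5-dimethoxyphenyl)methanone; 6 (4-methoxybenzyl)magnesium chloride
Product: 8 3-bromo-2-[1-(3,5-dimethoxyphenyl)-2-(4-methoxyphenyl)ethenyl]-5-methoxyphenol (E/Z mixture), via tertiary carbinol 7 (not isolated)
Conditions: 6 (3.5 equiv), THF, 0 → 23 °C; aq. NH4Cl; crude in PhMe, PPTS (10 mol %), 50 °C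
Reagents that add atoms: none
Why: Grignard addition to a non-enolisable 2-hydroxybenzophenone, then mild acid-catalysed E1 dehydration of the ortho-hydroxy tertiary diaryl carbinol (through its ortho-quinone methide) should give the triarylethene, whose geometry need not be controlled and which this weak acid should not cyclise.

Step 5
Reactants: 8 3-bromo-2-[1-(3,5-dimethoxyphenyl)-2-(4-methoxyphenyl)ethenyl]-5-methoxyphenol (E/Z mixture)
Product: 9 (2R,3R)-4-bromo-3-(3,5-dimethoxyphenyl)-6-methoxy-2-(4-methoxyphenyl)-2,3-dihydro-1-benzofuran (trans)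
Conditions: acid A (5 mol %, whichever enantiomer leads to the (2R,3R) ring), CHCl3, 5 Å MS, −30 °C, 0.02 M
Reagents that add atoms: none
Why: Proposed new method: acid A should transfer its proton to the diaryl-substituted alkene carbon (future C3) of either alkene isomer, leaving a 4-methoxybenzylic cation at C2 held as a contact ion pair with the chiral imidodiphosphorimidate anion, and the ortho phenol oxygen, hydrogen-bonded to the same anion, then closes O1–C2. The closest known reactions are the achiral acid-mediated cyclisation of 2-hydroxystilbenes to 2-aryl-2,3-dihydrobenzofurans and the intramolecular hydroalkoxylation of alkenes by confined chiral imidodiphosphorimidate acids. Ring C closes by oxygen capture of the benzylic cation, a formally 5-endo-trig Markovnikov hydroalkoxylation that forms the O1–C2 bond. C3 is set by the face of proton delivery inside the chiral pocket of the anion (catalyst control), and C2 follows from it because oxygen adds anti to the C3 aryl group, which gives the trans ring. The step needs regioselective productive protonation and E/Z convergence: protonation at the other carbon gives a diarylmethyl (ortho-quinone-methide type) cation that cannot close a five-membered ring and only returns alkene, so it equilibrates the E and Z isomers and all material should drain through the ion pair that the para-methoxy group stabilises. Low temperature and a low acid loading keep the closure kinetic so that the product ether does not reopen.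

Step 6
Reactants: 2 2-bromo-6-hydroxy-4-methoxybenzaldehyde
Product: 10 sodium 3-bromo-2-formyl-5-methoxyphenolate (anhydrous solid, one batch for steps 7 and 11)
Conditions: NaH (1.0 equiv), THF, 0 → 23 °C; evaporate, wash with dry hexane, dry in vacuo; store under Ar
Reagents that add atoms: sodium hydride [H-].[Na+]
Why: Irreversible acid–base deprotonation of the acidic salicylaldehyde phenol by NaH should give the sodium phenolate as an isolable, storable salt, so that the aldehyde carries no acidic proton when it meets an aryllithium.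

Step 7
Reactants: 9 (2R,3R)-4-bromo-3-(3,5-dimethoxyphenyl)-6-methoxy-2-(4-methoxyphenyl)-2,3-dihydro-1-benzofuran; 10 sodium 3-bromo-2-formyl-5-methoxyphenolate
Product: 12 3-bromo-2-[(ArC)(hydroxy)methyl]-5-methoxyphenol (both carbinol epimers), via aryllithium 11 (not isolated)
Conditions: n-BuLi (1.05 equiv), THF, −78 °C, 10 min; then 10 (1.3 equiv) in THF, −78 → −20 °C; aq. NH4Cl
Reagents that add atoms: none
Why: Bromine–lithium exchange at C4 of ring C outruns deprotonation at −78 °C, and the aryllithium adds 1,2 to the aldehyde of the phenolate salt, which cannot quench it; the carbinol centre is removed in step 8.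

Step 8
Reactants: 12 3-bromo-2-[(ArC)(hydroxy)methyl]-5-methoxyphenol
Product: 13 (2-bromo-6-hydroxy-4-methoxyphenyl)(ArC)methanone
Conditions: activated MnO2 (20 equiv), CH2Cl2, 23 → 40 °C
Reagents that add atoms: none
Why: MnO2 oxidation of a doubly benzylic alcohol under neutral conditions, which should leave the benzylic ether of ring C and its two stereocentres untouched.

Step 9
Reactants: 13 (2-bromo-6-hydroxy-4-methoxyphenyl)(ArC)methanone; 6 (4-methoxybenzyl)magnesium chloride
Product: 15 3-bromo-2-[1-(ArC)-2-(4-methoxyphenyl)ethenyl]-5-methoxyphenol (E/Z mixture), via tertiary carbinol 14 (not isolated)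
Conditions: 6 (3.5 equiv), LaCl3·2LiCl (1 equiv), THF, 0 → 23 °C; aq. NH4Cl; crude in PhMe, PPTS (10 mol %), 50 °C
Reagents that add atoms: none
Why: Lanthanum-assisted Grignard addition to a hindered non-enolisable ketone and mild E1 dehydration as in step 4; PPTS is too weak to ionise ring C.

Step 10
Reactants: 15 3-bromo-2-[1-(ArC)-2-(4-methoxyphenyl)ethenyl]-5-methoxyphenol (E/Z mixture)
Product: 16 (2S,3S)-4-bromo-3-(ArC)-6-methoxy-2-(4-methoxyphenyl)-2,3-dihydro-1-benzofuran (rings B and C, both trans)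
Conditions: acid A (5 mol %, enantiomer giving the (2S,3S) ring), CHCl3, 5 Å MS, −30 °C, 0.02 M
Reagents that add atoms: none
Why: Proposed new method: the same ion-pair manifold as in step 5 (protonation at the diaryl carbon, phenol capture of the 4-methoxybenzylic cation; closest known type is confined-acid intramolecular hydroalkoxylation of alkenes), now with the mirror-image acid, so that proton delivery sets C3 of ring B as S under catalyst control and anti closure sets C2 as S (trans), while the low temperature should keep ring C closed.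

Step 11
Reactants: 16 (2S,3S)-4-bromo-3-(ArC)-6-methoxy-2-(4-methoxyphenyl)-2,3-dihydro-1-benzofuran; 10 sodium 3-bromo-2-formyl-5-methoxyphenolate
Product: 18 3-bromo-2-[(ArBC)(hydroxy)methyl]-5-methoxyphenol (both carbinol epimers), via aryllithium 17 (not isolated)
Conditions: n-BuLi (1.05 equiv), THF, −78 °C, 10 min; then 10 (1.3 equiv) in THF, −78 → −20 °C; aq. NH4Cl
Reagents that add atoms: none
Why: Bromine–lithium exchange at C4 of ring B and 1,2-addition of the aryllithium to the aldehyde of the phenolate salt, as in step 7.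

Step 12
Reactants: 18 3-bromo-2-[(ArBC)(hydroxy)methyl]-5-methoxyphenol
Product: 19 (2-bromo-6-hydroxy-4-methoxyphenyl)(ArBC)methanone
Conditions: activated MnO2 (20 equiv), CH2Cl2, 23 → 40 °C
Reagents that add atoms: none
Why: MnO2 oxidation of a doubly benzylic alcohol under neutral conditions, as in step 8.

Step 13
Reactants: 19 (2-bromo-6-hydroxy-4-methoxyphenyl)(ArBC)methanone; 6 (4-methoxybenzyl)magnesium chloride
Product: 21 3-bromo-2-[1-(ArBC)-2-(4-methoxyphenyl)ethenyl]-5-methoxyphenol (E/Z mixture), via tertiary carbinol 20 (not isolated)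
Conditions: 6 (3.5 equiv), LaCl3·2LiCl (1 equiv), THF, 0 → 23 °C; aq. NH4Cl; crude in PhMe, PPTS (10 mol %), 50 °C
Reagents that add atoms: none
Why: Lanthanum-assisted Grignard addition to the hindered ketone and mild E1 dehydration, as in step 9.

Step 14
Reactants: 21 3-bromo-2-[1-(ArBC)-2-(4-methoxyphenyl)ethenyl]-5-methoxyphenol (E/Z mixture)
Product: 22 (2R,3R)-4-bromo-3-(ArBC)-6-methoxy-2-(4-methoxyphenyl)-2,3-dihydro-1-benzofuran (rings A, B and C, all trans)
Conditions: acid A (10 mol %, enantiomer giving the (2R,3R) ring), CHCl3, 5 Å MS, −30 °C, 0.02 M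
Reagents that add atoms: none
Why: Proposed new method: third use of the chiral-acid protonation and phenol capture (closest known type is confined-acid intramolecular hydroalkoxylation of alkenes), in which the acid enantiomer of step 5 should deliver the proton to set C3 of ring A as R and anti closure of O1–C2 should set C2 as R (trans).

Step 15
Reactants: 22 (2R,3R)-4-bromo-3-(ArBC)-6-methoxy-2-(4-methoxyphenyl)-2,3-dihydro-1-benzofuran
Product: 23 the octaphenol of 22 (all eight methoxy groups as hydroxy groups, C4 bromide of ring A kept)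
Conditions: BBr3 (24 equiv), CH2Cl2, −78 → 23 °C; then MeOH, H2O
Reagents that add atoms: none
Why: BBr3 cleavage of aryl methyl ethers, run before the stilbene is installed so that no acid-sensitive alkene is present; any reversible opening of a benzylic C2–O bond should reclose to the trans ring with C3 untouched.

Step 16
Reactants: 23 the octaphenol bromide
Product: 24 the octaacetate of 23
Conditions: Ac2O, pyridine, DMAP (cat.), 23 °C
Reagents that add atoms: acetic anhydride CC(=O)OC(C)=O
Why: Standard phenol acetylation, which makes the polyphenol handleable and keeps phenoxides out of the palladium step.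

Step 17
Reactants: 24 the octaacetate bromide; 25 3,4-diacetoxystyrene
Product: 26 the decaacetate of the target (E-stilbene)
Conditions: Pd2(dba)3 (5 mol %), P(t-Bu)3·HBF4 (12 mol %), Cy2NMe (1.5 equiv), 25 (2 equiv), 1,4-dioxane, 80 °C
Reagents that add atoms: none
Why: Mizoroki–Heck coupling of the ortho-substituted aryl bromide with a styrene under a bulky electron-rich phosphine on zerovalent palladium; syn insertion and syn β-hydride elimination should give the E-alkene, and the hindered amine base spares the acetates.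

Step 18
Reactants: 26 the decaacetate
Product: 27 the target, 4-[(E)-2-{(2R,3R)-3-[(2S,3S)-3-[(2R,3R)-3-(3,5-dihydroxyphenyl)-6-hydroxy-2-(4-hydroxyphenyl)-2,3-dihydro-1-benzofuran-4-yl]-6-hydroxy-2-(4-hydroxyphenyl)-2,3-dihydro-1-benzofuran-4-yl]-6-hydroxy-2-(4-hydroxyphenyl)-2,3-dihydro-1-benzofuran-4-yl}ethenyl]benzene-1,2-diol
Conditions: NH3 (7 M in MeOH), degassed, Ar, 0 → 23 °C; evaporate; reversed-phase chromatography
Reagents that add atoms: none
Why: Ammonolysis of aryl acetates is fast under mild, acid-free conditions, so the stilbene cannot cyclise onto ring B and no stereocentre is touched; oxygen is excluded to protect the catechol.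

**Compound list**

1 | 2-bromo-4,6-dimethoxybenzaldehyde | COc1cc(OC)c(C=O)c(Br)c1 | starting material
2 | 2-bromo-6-hydroxy-4-methoxybenzaldehyde | COc1cc(O)c(C=O)c(Br)c1 | intermediate
3 | (3,5-dimethoxyphenyl)magnesium chloride | COc1cc(OC)cc([Mg]Cl)c1 | starting material
4 | 3-bromo-2-[(3,5-dimethoxyphenyl)(hydroxy)methyl]-5-methoxyphenol (racemic) | COc1cc(O)c(C(O)c2cc(OC)cc(OC)c2)c(Br)c1 | intermediate
5 | (2-bromo-6-hydroxy-4-methoxyphenyl)(3,5-dimethoxyphenyl)methanone | COc1cc(O)c(C(=O)c2cc(OC)cc(OC)c2)c(Br)c1 | intermediate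
6 | (4-methoxybenzyl)magnesium chloride | COc1ccc(C[Mg]Cl)cc1 | starting material
7 | 3-bromo-2-[1-(3,5-dimethoxyphenyl)-1-hydroxy-2-(4-methoxyphenyl)ethyl]-5-methoxyphenol (racemic, not isolated) | COc1ccc(CC(O)(c2cc(OC)cc(OC)c2)c2c(O)cc(OC)cc2Br)cc1 | intermediate
8 | 3-bromo-2-[1-(3,5-dimethoxyphenyl)-2-(4-methoxyphenyl)ethenyl]-5-methoxyphenol (E/Z mixture) | COc1ccc(C=C(c2cc(OC)cc(OC)c2)c2c(O)cc(OC)cc2Br)cc1 | intermediate
9 | (2R,3R)-4-bromo-3-(3,5-dimethoxyphenyl)-6-methoxy-2-(4-methoxyphenyl)-2,3-dihydro-1-benzofuran | Brc1cc(OC)cc2c1[C@@H](c1cc(OC)cc(OC)c1)[C@H](c1ccc(OC)cc1)O2 | intermediate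
10 | sodium 3-bromo-2-formyl-5-methoxyphenolate | COc1cc([O-])c(C=O)c(Br)c1.[Na+] | intermediate
11 | (ArC)lithium, the C4 aryllithium of ring C (not isolated) | [Li]c1cc(OC)cc2c1[C@@H](c1cc(OC)cc(OC)c1)[C@H](c1ccc(OC)cc1)O2 | intermediate
12 | 3-bromo-2-[(ArC)(hydroxy)methyl]-5-methoxyphenol (both carbinol epimers) | OC(c1c(O)cc(OC)cc1Br)c1cc(OC)cc2c1[C@@H](c1cc(OC)cc(OC)c1)[C@H](c1ccc(OC)cc1)O2 | intermediate
13 | (2-bromo-6-hydroxy-4-methoxyphenyl)(ArC)methanone | O=C(c1c(O)cc(OC)cc1Br)c1cc(OC)cc2c1[C@@H](c1cc(OC)cc(OC)c1)[C@H](c1ccc(OC)cc1)O2 | intermediate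
14 | 3-bromo-2-[1-(ArC)-1-hydroxy-2-(4-methoxyphenyl)ethyl]-5-methoxyphenol (both carbinol epimers, not isolated) | OC(Cc1ccc(OC)cc1)(c1c(O)cc(OC)cc1Br)c1cc(OC)cc2c1[C@@H](c1cc(OC)cc(OC)c1)[C@H](c1ccc(OC)cc1)O2 | intermediate
15 | 3-bromo-2-[1-(ArC)-2-(4-methoxyphenyl)ethenyl]-5-methoxyphenol (E/Z mixture) | COc1ccc(C=C(c2c(O)cc(OC)cc2Br)c2cc(OC)cc3c2[C@@H](c2cc(OC)cc(OC)c2)[C@H](c2ccc(OC)cc2)O3)cc1 | intermediate
16 | (2S,3S)-4-bromo-3-(ArC)-6-methoxy-2-(4-methoxyphenyl)-2,3-dihydro-1-benzofuran | COc1ccc([C@H]2Oc3cc(OC)cc(Br)c3[C@@H]2c2cc(OC)cc3c2[C@@H](c2cc(OC)cc(OC)c2)[C@H](c2ccc(OC)cc2)O3)cc1 | intermediate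
17 | (ArBC)lithium, the C4 aryllithium of ring B (not isolated) | COc1ccc([C@H]2Oc3cc(OC)cc([Li])c3[C@@H]2c2cc(OC)cc3c2[C@@H](c2cc(OC)cc(OC)c2)[C@H](c2ccc(OC)cc2)O3)cc1 | intermediate
18 | 3-bromo-2-[(ArBC)(hydroxy)methyl]-5-methoxyphenol (both carbinol epimers) | COc1ccc([C@H]2Oc3cc(OC)cc(C(O)c4c(O)cc(OC)cc4Br)c3[C@@H]2c2cc(OC)cc3c2[C@@H](c2cc(OC)cc(OC)c2)[C@H](c2ccc(OC)cc2)O3)cc1 | intermediate
19 | (2-bromo-6-hydroxy-4-methoxyphenyl)(ArBC)methanone | COc1ccc([C@H]2Oc3cc(OC)cc(C(=O)c4c(O)cc(OC)cc4Br)c3[C@@H]2c2cc(OC)cc3c2[C@@H](c2cc(OC)cc(OC)c2)[C@H](c2ccc(OC)cc2)O3)cc1 | intermediate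
20 | 3-bromo-2-[1-(ArBC)-1-hydroxy-2-(4-methoxyphenyl)ethyl]-5-methoxyphenol (both carbinol epimers, not isolated) | COc1ccc([C@H]2Oc3cc(OC)cc(C(O)(Cc4ccc(OC)cc4)c4c(O)cc(OC)cc4Br)c3[C@@H]2c2cc(OC)cc3c2[C@@H](c2cc(OC)cc(OC)c2)[C@H](c2ccc(OC)cc2)O3)cc1 | intermediate
21 | 3-bromo-2-[1-(ArBC)-2-(4-methoxyphenyl)ethenyl]-5-methoxyphenol (E/Z mixture) | COc1ccc([C@H]2Oc3cc(OC)cc(C(=Cc4ccc(OC)cc4)c4c(O)cc(OC)cc4Br)c3[C@@H]2c2cc(OC)cc3c2[C@@H](c2cc(OC)cc(OC)c2)[C@H](c2ccc(OC)cc2)O3)cc1 | intermediate
22 | (2R,3R)-4-bromo-3-(ArBC)-6-methoxy-2-(4-methoxyphenyl)-2,3-dihydro-1-benzofuran | COc1ccc([C@H]2Oc3cc(OC)cc([C@@H]4c5c(Br)cc(OC)cc5O[C@H]4c4ccc(OC)cc4)c3[C@@H]2c2cc(OC)cc3c2[C@@H](c2cc(OC)cc(OC)c2)[C@H](c2ccc(OC)cc2)O3)cc1 | intermediate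
23 | (2R,3R)-4-bromo-3-{(2S,3S)-3-[(2R,3R)-3-(3,5-dihydroxyphenyl)-6-hydroxy-2-(4-hydroxyphenyl)-2,3-dihydro-1-benzofuran-4-yl]-6-hydroxy-2-(4-hydroxyphenyl)-2,3-dihydro-1-benzofuran-4-yl}-2-(4-hydroxyphenyl)-2,3-dihydro-1-benzofuran-6-ol | Oc1ccc([C@H]2Oc3cc(O)cc([C@@H]4c5c(Br)cc(O)cc5O[C@H]4c4ccc(O)cc4)c3[C@@H]2c2cc(O)cc3c2[C@@H](c2cc(O)cc(O)c2)[C@H](c2ccc(O)cc2)O3)cc1 | intermediate
24 | octaacetate of 23 | CC(=O)Oc1ccc([C@H]2Oc3cc(OC(C)=O)cc([C@@H]4c5c(Br)cc(OC(C)=O)cc5O[C@H]4c4ccc(OC(C)=O)cc4)c3[C@@H]2c2cc(OC(C)=O)cc3c2[C@@H](c2cc(OC(C)=O)cc(OC(C)=O)c2)[C@H](c2ccc(OC(C)=O)cc2)O3)cc1 | intermediate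
25 | 3,4-diacetoxystyrene (4-ethenyl-1,2-phenylene diacetate) | CC(=O)Oc1ccc(C=C)cc1OC(C)=O | starting material
26 | decaacetate of the target (E-stilbene) | CC(=O)Oc1ccc([C@H]2Oc3cc(OC(C)=O)cc([C@@H]4c5c(/C=C/c6ccc(OC(C)=O)c(OC(C)=O)c6)cc(OC(C)=O)cc5O[C@H]4c4ccc(OC(C)=O)cc4)c3[C@@H]2c2cc(OC(C)=O)cc3c2[C@@H](c2cc(OC(C)=O)cc(OC(C)=O)c2)[C@H](c2ccc(OC(C)=O)cc2)O3)cc1 | intermediate
27 | target CNP0099535.1 | Oc1ccc([C@H]2Oc3cc(O)cc([C@@H]4c5c(/C=C/c6ccc(O)c(O)c6)cc(O)cc5O[C@H]4c4ccc(O)cc4)c3[C@@H]2c2cc(O)cc3c2[C@@H](c2cc(O)cc(O)c2)[C@H](c2ccc(O)cc2)O3)cc1 | target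

**Totals**

- Total step count: 18.
- Longest linear sequence: 17 steps (1 → 2 → 4 → 5 → 8 → 9 → 12 → … → 27; step 6 is a one-step side branch from 2).

**Steps most likely to fail**

Step 5. The proton delivery may discriminate the two alkene faces poorly, an uncatalysed or reversible closure may erode the enantiomeric purity, or the acid may be consumed in unproductive protonation. The fallback closes the ring by C2–C3 bond formation with a chiral rhodium carbene instead; it sets out from 5 and comes back at 9. Alkylation of 5 with 4-methoxybenzyl chloride (K2CO3, NaI, DMF) should give [2-bromo-4-methoxy-6-(4-methoxybenzyloxy)phenyl](3,5-dimethoxyphenyl)methanone F1. Hydrazine hydrate and AcOH in hot EtOH should convert it into the hydrazone F2, and MnO2 should oxidise this to the diaryldiazomethane F3 (not isolated). Rh2(S-PTAD)4 (a chiral carboxylate of divalent rhodium) or its mirror image, whichever gives 3R, should insert the donor/donor carbene into the 4-methoxybenzylic C–H bond to give the cis ring, (2S,3R)-4-bromo-3-(3,5-dimethoxyphenyl)-6-methoxy-2-(4-methoxyphenyl)-2,3-dihydro-1-benzofuran F4. CF3CO2H in CH2Cl2 should then epimerise C2 through reversible C2–O ionisation to the trans isomer 9, with C3 retained.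

Step 10. The resident stereocentres of ring C may override the catalyst (mismatched double stereodifferentiation), or protonation of the more hindered alkene may be too slow at a temperature that keeps ring C intact. The fallback gives up catalyst control; it sets out from 15 and comes back at 16. The E/Z mixture 15 is closed with an achiral acid under equilibrating conditions (CF3SO3H 10 mol %, CH2Cl2, 0 → 23 °C), the known acid-mediated cyclisation of 2-hydroxystilbenes. This should give the two trans ring B isomers, which are diastereomers because ring C is already enantiopure. 16 is then separated by chromatography from its ring B epimer pair, (2R,3R)-4-bromo-3-(ArC)-6-methoxy-2-(4-methoxyphenyl)-2,3-dihydro-1-benzofuran F5.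

Step 14. The same mismatch may occur with two resident rings, and the acid may open rings B or C while ring A is still closing. The fallback again relies on substrate control and separation; it sets out from 21 and comes back at 22. 21 is cyclised with CF3SO3H (10 mol %, CH2Cl2, 0 → 23 °C) to the two trans ring A isomers, and 22 is separated by chromatography from the ring A diastereomer, (2S,3S)-4-bromo-3-(ArBC)-6-methoxy-2-(4-methoxyphenyl)-2,3-dihydro-1-benzofuran F6.

Further compounds
F1 | step 5 | [2-bromo-4-methoxy-6-(4-methoxybenzyloxy)phenyl](3,5-dimethoxyphenyl)methanone | COc1ccc(COc2cc(OC)cc(Br)c2C(=O)c2cc(OC)cc(OC)c2)cc1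
F2 | step 5 | hydrazone of F1 | COc1ccc(COc2cc(OC)cc(Br)c2C(=NN)c2cc(OC)cc(OC)c2)cc1
F3 | step 5 | [2-bromo-4-methoxy-6-(4-methoxybenzyloxy)phenyl](3,5-dimethoxyphenyl)diazomethane (not isolated) | COc1ccc(COc2cc(OC)cc(Br)c2C(=[N+]=[N-])c2cc(OC)cc(OC)c2)cc1
F4 | step 5 | (2S,3R)-4-bromo-3-(3,5-dimethoxyphenyl)-6-methoxy-2-(4-methoxyphenyl)-2,3-dihydro-1-benzofuran (cis) | Brc1cc(OC)cc2c1[C@@H](c1cc(OC)cc(OC)c1)[C@@H](c1ccc(OC)cc1)O2
F5 | step 10 | (2R,3R)-4-bromo-3-(ArC)-6-methoxy-2-(4-methoxyphenyl)-2,3-dihydro-1-benzofuran (ring B diastereomer of 16) | COc1ccc([C@@H]2Oc3cc(OC)cc(Br)c3[C@H]2c2cc(OC)cc3c2[C@@H](c2cc(OC)cc(OC)c2)[C@H](c2ccc(OC)cc2)O3)cc1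
F6 | step 14 | (2S,3S)-4-bromo-3-(ArBC)-6-methoxy-2-(4-methoxyphenyl)-2,3-dihydro-1-benzofuran (ring A diastereomer of 22) | COc1ccc([C@H]2Oc3cc(OC)cc([C@H]4c5c(Br)cc(OC)cc5O[C@@H]4c4ccc(OC)cc4)c3[C@@H]2c2cc(OC)cc3c2[C@@H](c2cc(OC)cc(OC)c2)[C@H](c2ccc(OC)cc2)O3)cc1
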